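Ask first what each flask must hold at its end, then how fast it gets there.

| setting | north-west | dawn | winter | midnight |
|---|---|---|---|---|
| solid substrate | 0.050 M | 0.10 M | 0.10 M | 0.10 M |
| first nucleophile | 0.090 M | 0.0900 M | 0.0900 M | 0.0900 M |
| second nucleophile | 0.060 M | 0.0600 M | 0.0600 M | 0.0600 M |
| capture agent | 2 mM | 2.00 mM | 2.00 mM | 2.00 mM |
| temperature | 55 °C | 55 °C | 5 °C | 30 °C |
| remark | run made earlier |  |  |  |
| time |  | 4.0 d | 4.0 d | 4.0 d |
- north-west (time / h: target / %, solid substrate / %): 4.00: 31, 55; 8.00: 64, 8; 12.0: 72, 0; 15.0: 71, 2; 20.0: 69, 0

(readings scatter by 2 percentage points)
- as a solid, counted per litre of solution: solid substrate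
- steps under discussion: second nucleophile + open intermediate -> other capture product; open intermediate + capture agent -> trapped intermediate; starting material <-> open intermediate; first nucleophile + open intermediate -> target; solid substrate <-> starting material
- at the start none of the solid substrate is in solution
- what has only dissolved of solid substrate counts as not reacted
- the earlier runs do not show what temperature does; that part of a forecast is a guess
1. the flask that comes out highest in amount of target, in percent of the solid substrate charged, or "all alike" when all lie within 1.5 percentage points (dawn / winter / midnight / all alike)
2. target at the end, in percent of the solid substrate charged, dawn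
3. target at the end, in percent of the solid substrate charged, winter
4. target at the end, in percent of the solid substrate charged, midnight

In the north-west run the solid substrate reads near zero from 12.0 h on, and the last three target readings average 70.7%, level within the scatter of 2 percentage points. The target therefore looks stable. The rest is counted here as other capture product, which neglects the capture agent, at most 4.00% of that charge.

The steps under discussion send the open intermediate to target with the first nucleophile and to other capture product with the second. Each capture runs in proportion to its own nucleophile, and integrating the ratio of the two removes time:

ln(charged c(first nucleophile) / c(first nucleophile)) = S · ln(charged c(second nucleophile) / c(second nucleophile))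

The north-west plateau gives

S = 1.78

This S, the selectivity factor, is the rate constant of capture by the first nucleophile over that of capture by the second at 55 °C, read from scattered readings.

In dawn the nucleophiles together, 0.150 M, exceed the 0.10 M of solid substrate, which makes it the limiting reagent. The split at the start gives

c(target) ≈ 72.7 mM

That is a first guess, and it uses up the first nucleophile faster, as a share of charge, than the second. Averaging each guess with what the integrated rule returns gives

c(target) ≈ 68.2 mM, then 67.6 mM

So this reckoning puts dawn at 67.6%. Between 4.00 h and 8.00 h the solid readings of the north-west run fell by 5.88 mM h⁻¹, so at that rate dawn needs about 17.0 h, less than the 4.0 d allowed.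

The runs show nothing of temperature. Holding S constant is a guess and the weak link, and it puts winter and midnight on the dawn figure, all alike, if their solid is gone in time.

The forecast differs for the colder flasks, naming dawn with 69%, 1.5% and 36% for dawn, winter and midnight, and saying of them “this part is a guess, assuming Ea ≈ 80 kJ/mol”.

The flasks give 67.3% in dawn, 49.7% in winter and 59.1% in midnight, with dawn highest.

    second nucleophile + open intermediate → other capture product (k = 20.8 M⁻¹ min⁻¹, Ea = 40.0 kJ mol⁻¹)
    open intermediate + capture agent → trapped intermediate (k = 0.0492 M⁻¹ min⁻¹, Ea = 66.0 kJ mol⁻¹)
    starting material ⇌ open intermediate (K = 0.0414, k = 0.00244 min⁻¹, Ea = 94.0 kJ mol⁻¹, ΔH = −28.0 kJ mol⁻¹)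
    first nucleophile + open intermediate → target (k = 9.16 M⁻¹ min⁻¹, Ea = 61.0 kJ mol⁻¹)
    solid substrate ⇌ starting material, rate k5*(cs5 - [starting material]) while solid is left; crystals form when [starting material] > cs5 (solubility = 0.0810 M, k = 0.00118 min⁻¹)
    (constants at 5 °C)

The reforged link is the ratio of the two capture constants, which at 5 °C in winter is 0.440, below the 1.78 read at 55 °C, while the end amounts of midnight put it at 0.931 between them. Carried to the neighbour of midnight with 0.15 M of second nucleophile, that value gives a first guess of 35.8 mM target, one averaging with the integrated rule turns this into 36.4%, and that flask ends at 36.2% target.

(The readings come from a simulation for an exercise.)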